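**Plan**
- Retrosynthetic cuts: first the two aryl–O–CH(CH3) ether bonds of the threo side chains; then, in one step, O1–C5 and C2–C(ring A) of the oxolane; then C5–C(ring B); last C3–C4, which joins two propanoyl units.
- Forward: homocoupling of two molecules of a propanoyl oxazolidinone gives the (3R,4R)-dimethyl unit as its anhydride, which the ring B Grignard reagent opens. Reduction, lactonisation, methylenation, mesylation and ozonolysis then give a C5 mesylate carrying a C2 aldehyde.
- The oxolane is the only ring made. Ring A adds to C2 and the new alkoxide O1 closes on C5 with inversion (step 12). The side chains are then attached to the two para phenols, and the allyl ether on ring A is cleaved last.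
- Enabling feature: O1 is 1,4 to C5 across C2–C3–C4, and C2 and C5 are both benzylic. The para oxygen of ring B, needed later as an ether oxygen, can be held as a tosylate, which makes the C5 mesylate a pure SN2 centre.
- Stereochemistry: C3/C4 from the (S)-benzyl oxazolidinone; C5 from Felkin–Anh reduction followed by inversion; C2 from Felkin–Anh aryl addition; side-chain centres from ethyl (S)-lactate (inversion) and Felkin–Anh borohydride reduction.

Key step: step 12

Remark: oxolane atoms are numbered O1, C2 (bears ring A, the ring that ends as the free phenol), C3, C4, C5 (bears ring B, the methoxy ring). Ts = 4-methylbenzenesulfonyl, Ms = methanesulfonyl.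
Assumption: the enolate coupling of step 1 takes place on the face of each enolate that is open in alkylations of the same oxazolidinone, which leads to the (2R,3R) dimer.

**Route**

Step 1
Reactants: 1 (S)-4-benzyl-3-propanoyl-1,3-oxazolidin-2-one (2 equiv)
Product: 3 (4S,4'S)-3,3'-[(2R,3R)-2,3-dimethylbutanedioyl]bis(4-benzyl-1,3-oxazolidin-2-one), via lithium enolate 2 (not isolated)
Conditions: LiN(i-Pr)2 (1.1 equiv per imide), THF, −78 °C; then TiCl4 (1.1 equiv per imide), −78 °C → 0 °C
Reagents that add atoms: none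
Why: Oxidative enolate homocoupling, in which tetravalent titanium oxidises the chelated (Z)-enolate and two molecules of 1 are joined at their α-carbons, each on the face away from its benzyl group, should give the (2R,3R) dimer.

Step 2
Reactants: 3 the bis-imide
Product: 4 (2R,3R)-2,3-dimethylbutanedioic acid
Conditions: LiOH, H2O2, THF/H2O, 0 °C; then Na2SO3; HCl
Reagents that add atoms: hydrogen peroxide, OO
Why: Hydroperoxide cleavage of N-acyl oxazolidinones attacks the exocyclic carbonyl only and leaves the α-stereocentres untouched.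

Step 3
Reactants: 4 (2R,3R)-2,3-dimethylbutanedioic acid
Product: 5 (3R,4R)-3,4-dimethyloxolane-2,5-dione
Conditions: AcCl, 50 °C; evaporation
Reagents that add atoms: none
Why: Cyclodehydration of a succinic acid by an acid chloride, at a temperature at which the trans anhydride should not epimerise.

Step 4
Reactants: 6 4-bromo-2-methoxyphenol
Product: 7 4-bromo-2-methoxyphenyl 4-methylbenzenesulfonate
Conditions: TsCl, Et3N, DMAP (cat.), CH2Cl2, 0 → 23 °C
Reagents that add atoms: 4-methylbenzenesulfonyl chloride, Cc1ccc(cc1)S(=O)(=O)Cl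
Why: Phenol sulfonylation; the tosylate protects the para oxygen of ring B and is the electron-withdrawing helper of the key step.

Step 5
Reactants: 7 the ring B bromide, 5 the anhydride
Product: 9 (2R,3R)-4-[3-methoxy-4-(tosyloxy)phenyl]-2,3-dimethyl-4-oxobutanoic acid, via ring B Grignard reagent 8 (not isolated)
Conditions: 7, i-PrMgCl·LiCl, THF, 0 → 23 °C; then added to 5, THF, −78 → −40 °C; 1 M HCl
Reagents that add atoms: none
Why: Bromine–magnesium exchange tolerates the aryl sulfonate, and an aryl Grignard reagent opens a cyclic anhydride only once because the carboxylate formed shields the second carbonyl; the two carbonyls of the C2-symmetric anhydride are equivalent.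

Step 6
Reactants: 9 the keto acid
Product: 11 (3R,4R,5R)-5-[3-methoxy-4-(tosyloxy)phenyl]-3,4-dimethyloxolan-2-one, via hydroxy acid 10 (not isolated)
Conditions: LiBH(s-Bu)3, THF, −78 °C; 1 M HCl; then TsOH (cat.), CH2Cl2, 23 °C
Reagents that add atoms: none
Why: Felkin–Anh reduction of the α-methyl aryl ketone by a bulky hydride should place the new hydroxyl anti to the α-methyl group (the future C5, R), and acid closes the γ-hydroxy acid to the all-trans lactone.

Step 7
Reactants: 11 the lactone
Product: 13 (1R,2R,3S)-1-[3-methoxy-4-(tosyloxy)phenyl]-2,3-dimethylpent-4-en-1-ol, via lactol 12 (not isolated)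
Conditions: i-Bu2AlH, CH2Cl2, −78 °C; aq. potassium sodium tartrate (KNaC4H4O6); crude lactol, Ph3PCH3Br, KN(SiMe3)2, THF, 0 → 23 °C
Reagents that add atoms: methyltriphenylphosphonium bromide, C[P+](c1ccccc1)(c1ccccc1)c1ccccc1.[Br-]
Why: Partial reduction of the lactone and Wittig methylenation of the open hydroxy aldehyde form of the lactol; the alkene masks the C2 aldehyde while C5 is activated.

Step 8
Reactants: 13 the alkenol
Product: 14 (1R,2R,3S)-1-[3-methoxy-4-(tosyloxy)phenyl]-2,3-dimethylpent-4-en-1-yl methanesulfonate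
Conditions: Ms2O, Et3N, DMAP (cat.), CH2Cl2, −20 °C; used without storage
Reagents that add atoms: methanesulfonic anhydride, CS(=O)(=O)OS(C)(=O)=O
Why: Sulfonylation with retention at C5; the anhydride avoids chloride, and the tosyloxy group para on ring B keeps the benzylic mesylate from ionising.

Step 9
Reactants: 14 the alkenyl mesylate
Product: 15 (1R,2R,3R)-1-[3-methoxy-4-(tosyloxy)phenyl]-2,3-dimethyl-4-oxobutyl methanesulfonate
Conditions: O3, CH2Cl2, −78 °C; then PPh3, −78 → 0 °C; used crude
Reagents that add atoms: ozone, [O-][O+]=O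
Why: Ozonolysis with reductive work-up cleaves the terminal alkene under neutral conditions that leave both sulfonates and the α-stereocentre intact.

Step 10
Reactants: 16 2-(allyloxy)phenol
Product: 17 2-(allyloxy)-4-bromophenol
Conditions: NBS, MeCN, 0 °C
Reagents that add atoms: N-bromosuccinimide, O=C1CCC(=O)N1Br
Why: Electrophilic aromatic bromination para to the free hydroxyl, the strongest donor on the ring, as with guaiacol.

Step 11
Reactants: 17 2-(allyloxy)-4-bromophenol
Product: 18 2-(allyloxy)-4-bromophenyl 4-methylbenzenesulfonate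
Conditions: TsCl, Et3N, DMAP (cat.), CH2Cl2, 0 → 23 °C
Reagents that add atoms: 4-methylbenzenesulfonyl chloride, Cc1ccc(cc1)S(=O)(=O)Cl
Why: Phenol sulfonylation as in step 4; the allyl ether marks the oxygen that ends as the free hydroxyl.

Step 12
Reactants: 18 the ring A bromide, 15 the aldehyde mesylate
Product: 21 2-(allyloxy)-4-{(2S,3R,4R,5S)-5-[3-methoxy-4-(tosyloxy)phenyl]-3,4-dimethyloxolan-2-yl}phenyl 4-methylbenzenesulfonate, via ring A Grignard reagent 19 (not isolated), via chloromagnesium alkoxide 20 (not isolated)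
Conditions: 18, i-PrMgCl·LiCl, THF, 0 → 23 °C; then added to 15, THF, −78 °C; then −78 → 23 °C
Reagents that add atoms: none
Why: The aryl Grignard reagent adds to the aldehyde carbon (the future C2), and the chloromagnesium alkoxide so formed attacks the benzylic carbon C5 from the face opposite the mesylate, so that the C2–aryl bond, the O1–C5 bond and the oxolane ring arise in one flask. The closest known reaction type is the addition of an organomagnesium reagent to a γ-halo or γ-sulfonyloxy carbonyl compound with in situ Williamson closure to a 2-substituted oxolane. The ring closes in the 5-exo-tet mode, with the leaving group outside the new ring. C2 is set by Felkin–Anh addition anti to the branched C4 substituent of the α-stereocentre C3, which should give the 2,3-syn (S) carbinol; C5 is set by inversion of the (R)-mesylate to (S), which puts ring B cis to the C4 methyl group. The step needs addition to the aldehyde ahead of enolisation or attack at sulfur, which the low temperature and the weakly basic aryl magnesium reagent should secure. It also needs substitution at C5 without ionisation, which the tosylate on the para oxygen of ring B should secure by removing the donor that would otherwise open a quinone-methide-type cation and lead to the trans isomer.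

Step 13
Reactants: 21 the oxolane bis-tosylate
Product: 22 2-(allyloxy)-4-[(2S,3R,4R,5S)-5-(4-hydroxy-3-methoxyphenyl)-3,4-dimethyloxolan-2-yl]phenol
Conditions: KOH, MeOH/THF, 60 °C; dilute HCl
Reagents that add atoms: none
Why: Hydroxide attacks the sulfur of aryl sulfonates and frees both para phenols, while the oxolane and the allyl ether are stable to base.

Step 14
Reactants: 23 ethyl (S)-lactate
Product: 24 (S)-2-hydroxy-N-methoxy-N-methylpropanamide
Conditions: MeNHOMe·HCl, i-PrMgCl, THF, −20 → 0 °C; dilute HCl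
Reagents that add atoms: N,O-dimethylhydroxylamine hydrochloride, CNOC.Cl
Why: Aminolysis of the ester by the magnesium amide of N,O-dimethylhydroxylamine (Weinreb amide formation) does not touch the stereocentre.

Step 15
Reactants: 24 the Weinreb amide, 25 (3,4-dimethoxyphenyl)magnesium bromide
Product: 26 (S)-1-(3,4-dimethoxyphenyl)-2-hydroxypropan-1-one
Conditions: 25 (3 equiv), THF, 0 °C; dilute HCl
Reagents that add atoms: none
Why: Grignard addition to a Weinreb amide stops at the chelated tetrahedral intermediate and gives the ketone on work-up; the first equivalent only deprotonates the hydroxyl.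

Step 16
Reactants: 26 the hydroxy ketone
Product: 27 (S)-1-(3,4-dimethoxyphenyl)-1-oxopropan-2-yl methanesulfonate
Conditions: Ms2O, Et3N, CH2Cl2, −20 °C
Reagents that add atoms: methanesulfonic anhydride, CS(=O)(=O)OS(C)(=O)=O
Why: Sulfonylation of the secondary alcohol with retention, cold and without chloride so that the α-keto stereocentre is kept.

Step 17
Reactants: 22 the bisphenol, 27 the keto mesylate (2.4 equiv)
Product: 28 bis-ketone in which each para oxygen of 22 carries an (R)-1-(3,4-dimethoxyphenyl)-1-oxopropan-2-yl group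
Conditions: K2CO3, DMF, 23 °C
Reagents that add atoms: none
Why: Twofold Williamson ether synthesis by SN2 attack of the phenoxides at the carbon next to the carbonyl inverts each lactate-derived centre from S to R.

Step 18
Reactants: 28 the bis-ketone
Product: 29 O-allyl manassantin B1, the bis-(1R,2R) alcohol with the allyl ether still on ring A
Conditions: Bu4NBH4, MeOH/CH2Cl2, −40 °C
Reagents that add atoms: none
Why: Felkin–Anh reduction with the aryloxy group anti to the incoming hydride, under a non-chelating ammonium borohydride, should give the threo (1R,2R) alcohol at both ketones.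

Step 19
Reactants: 29 O-allyl manassantin B1
Product: 30 manassantin B1
Conditions: Pd(PPh3)4 (5 mol %), morpholine, THF, 23 °C
Reagents that add atoms: none
Why: Tsuji–Trost deallylation, in which zerovalent palladium ionises the allyl aryl ether to a π-allyl complex that morpholine traps, under neutral conditions that spare the benzylic alcohols and the oxolane.

**Compound list**

1 | (S)-4-benzyl-3-propanoyl-1,3-oxazolidin-2-one | CCC(=O)N1[C@@H](Cc2ccccc2)COC1=O | starting material
2 | lithium (Z)-enolate of 1 | C/C=C(\[O-])N1[C@@H](Cc2ccccc2)COC1=O.[Li+] | intermediate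
3 | (4S,4'S)-3,3'-[(2R,3R)-2,3-dimethylbutanedioyl]bis(4-benzyl-1,3-oxazolidin-2-one) | O=C1OC[C@H](Cc2ccccc2)N1C(=O)[C@H](C)[C@@H](C)C(=O)N1[C@@H](Cc2ccccc2)COC1=O | intermediate
4 | (2R,3R)-2,3-dimethylbutanedioic acid | OC(=O)[C@H](C)[C@@H](C)C(=O)O | intermediate
5 | (3R,4R)-3,4-dimethyloxolane-2,5-dione | O=C1OC(=O)[C@H](C)[C@H]1C | intermediate
6 | 4-bromo-2-methoxyphenol | COc1cc(Br)ccc1O | starting material
7 | 4-bromo-2-methoxyphenyl 4-methylbenzenesulfonate | COc1cc(Br)ccc1OS(=O)(=O)c1ccc(C)cc1 | intermediate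
8 | [3-methoxy-4-(tosyloxy)phenyl]magnesium chloride (ring B Grignard reagent) | COc1cc([Mg]Cl)ccc1OS(=O)(=O)c1ccc(C)cc1 | intermediate
9 | (2R,3R)-4-[3-methoxy-4-(tosyloxy)phenyl]-2,3-dimethyl-4-oxobutanoic acid | OC(=O)[C@H](C)[C@@H](C)C(=O)c1ccc(OS(=O)(=O)c2ccc(C)cc2)c(OC)c1 | intermediate
10 | (2R,3R,4R)-4-hydroxy-4-[3-methoxy-4-(tosyloxy)phenyl]-2,3-dimethylbutanoic acid | OC(=O)[C@H](C)[C@@H](C)[C@@H](O)c1ccc(OS(=O)(=O)c2ccc(C)cc2)c(OC)c1 | intermediate
11 | (3R,4R,5R)-5-[3-methoxy-4-(tosyloxy)phenyl]-3,4-dimethyloxolan-2-one (all-trans) | O=C1O[C@@H](c2ccc(OS(=O)(=O)c3ccc(C)cc3)c(OC)c2)[C@H](C)[C@H]1C | intermediate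
12 | (3R,4R,5R)-5-[3-methoxy-4-(tosyloxy)phenyl]-3,4-dimethyloxolan-2-ol (lactol, both anomers) | OC1O[C@@H](c2ccc(OS(=O)(=O)c3ccc(C)cc3)c(OC)c2)[C@H](C)[C@H]1C | intermediate
13 | (1R,2R,3S)-1-[3-methoxy-4-(tosyloxy)phenyl]-2,3-dimethylpent-4-en-1-ol | O[C@@H](c1ccc(OS(=O)(=O)c2ccc(C)cc2)c(OC)c1)[C@H](C)[C@H](C=C)C | intermediate
14 | (1R,2R,3S)-1-[3-methoxy-4-(tosyloxy)phenyl]-2,3-dimethylpent-4-en-1-yl methanesulfonate | CS(=O)(=O)O[C@@H](c1ccc(OS(=O)(=O)c2ccc(C)cc2)c(OC)c1)[C@H](C)[C@H](C=C)C | intermediate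
15 | (1R,2R,3R)-1-[3-methoxy-4-(tosyloxy)phenyl]-2,3-dimethyl-4-oxobutyl methanesulfonate | CS(=O)(=O)O[C@@H](c1ccc(OS(=O)(=O)c2ccc(C)cc2)c(OC)c1)[C@H](C)[C@H](C=O)C | intermediate
16 | 2-(allyloxy)phenol | C=CCOc1ccccc1O | starting material
17 | 2-(allyloxy)-4-bromophenol | C=CCOc1cc(Br)ccc1O | intermediate
18 | 2-(allyloxy)-4-bromophenyl 4-methylbenzenesulfonate | C=CCOc1cc(Br)ccc1OS(=O)(=O)c1ccc(C)cc1 | intermediate
19 | [3-(allyloxy)-4-(tosyloxy)phenyl]magnesium chloride (ring A Grignard reagent) | C=CCOc1cc([Mg]Cl)ccc1OS(=O)(=O)c1ccc(C)cc1 | intermediate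
20 | chloromagnesium (1S,2R,3R,4R)-1-[3-(allyloxy)-4-(tosyloxy)phenyl]-4-(mesyloxy)-4-[3-methoxy-4-(tosyloxy)phenyl]-2,3-dimethylbutan-1-olate | CS(=O)(=O)O[C@@H](c1ccc(OS(=O)(=O)c2ccc(C)cc2)c(OC)c1)[C@H](C)[C@H]([C@H](O[Mg]Cl)c1ccc(OS(=O)(=O)c2ccc(C)cc2)c(OCC=C)c1)C | intermediate
21 | 2-(allyloxy)-4-{(2S,3R,4R,5S)-5-[3-methoxy-4-(tosyloxy)phenyl]-3,4-dimethyloxolan-2-yl}phenyl 4-methylbenzenesulfonate | Cc1ccc(cc1)S(=O)(=O)Oc1ccc(cc1OCC=C)[C@H]1O[C@H](c2ccc(OS(=O)(=O)c3ccc(C)cc3)c(OC)c2)[C@H](C)[C@H]1C | intermediate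
22 | 2-(allyloxy)-4-[(2S,3R,4R,5S)-5-(4-hydroxy-3-methoxyphenyl)-3,4-dimethyloxolan-2-yl]phenol | Oc1ccc(cc1OCC=C)[C@H]1O[C@H](c2ccc(O)c(OC)c2)[C@H](C)[C@H]1C | intermediate
23 | ethyl (S)-lactate | CCOC(=O)[C@H](C)O | starting material
24 | (S)-2-hydroxy-N-methoxy-N-methylpropanamide | CON(C)C(=O)[C@H](C)O | intermediate
25 | (3,4-dimethoxyphenyl)magnesium bromide | COc1ccc([Mg]Br)cc1OC | starting material
26 | (S)-1-(3,4-dimethoxyphenyl)-2-hydroxypropan-1-one | COc1ccc(cc1OC)C(=O)[C@H](C)O | intermediate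
27 | (S)-1-(3,4-dimethoxyphenyl)-1-oxopropan-2-yl methanesulfonate | COc1ccc(cc1OC)C(=O)[C@H](C)OS(C)(=O)=O | intermediate
28 | (2R)-1-(3,4-dimethoxyphenyl)-2-{2-(allyloxy)-4-[(2S,3R,4R,5S)-5-(4-{[(2R)-1-(3,4-dimethoxyphenyl)-1-oxopropan-2-yl]oxy}-3-methoxyphenyl)-3,4-dimethyloxolan-2-yl]phenoxy}propan-1-one | COc1ccc(C(=O)[C@@H](C)Oc2ccc([C@H]3O[C@H](c4ccc(O[C@H](C)C(=O)c5ccc(OC)c(OC)c5)c(OC)c4)[C@H](C)[C@H]3C)cc2OCC=C)cc1OC | intermediate
29 | O-allyl manassantin B1: (1R,2R)-1-(3,4-dimethoxyphenyl)-2-{2-(allyloxy)-4-[(2S,3R,4R,5S)-5-(4-{[(1R,2R)-1-(3,4-dimethoxyphenyl)-1-hydroxypropan-2-yl]oxy}-3-methoxyphenyl)-3,4-dimethyloxolan-2-yl]phenoxy}propan-1-ol | COc1ccc([C@@H](O)[C@@H](C)Oc2ccc([C@H]3O[C@H](c4ccc(O[C@H](C)[C@H](O)c5ccc(OC)c(OC)c5)c(OC)c4)[C@H](C)[C@H]3C)cc2OCC=C)cc1OC | intermediate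
30 | manassantin B1 | COc1ccc([C@@H](O)[C@@H](C)Oc2ccc([C@H]3O[C@H](c4ccc(O[C@H](C)[C@H](O)c5ccc(OC)c(OC)c5)c(OC)c4)[C@H](C)[C@H]3C)cc2O)cc1OC | target

**Step count and risks**

Total step count: 19. Longest linear sequence: 13 steps (1, 2, 3, 5, 6, 7, 8, 9, 12, 13, 17, 18, 19).

Steps most likely to fail:

Step 12. The aryl addition may show only moderate Felkin–Anh facial selectivity at C2. Chloride exchange or ionisation at C5 before closure would erode the inversion. Enolisation of the aldehyde by the Grignard reagent would epimerise C3. The fallback makes the C2 carbinol by catalyst-controlled reduction instead of arylation, with no halide present at the closure. It sets out from lactone 11. Ring A Grignard reagent 19 is added to 11 at −78 °C to give the hydroxy ketone F1. Ms2O/Et3N at −20 °C converts its free benzylic hydroxyl into the keto mesylate F2. Reduction with (R)-2-methyl-CBS-oxazaborolidine and catecholborane in toluene at −60 °C should give the (S)-carbinol, the hydroxy mesylate F3. K2CO3 in MeCN closes F3 with inversion at C5, and the route is rejoined at oxolane 21.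

Step 17. Enolisation of 27 or of the product under the basic conditions may erode the configuration of the new ether centres, and the second alkylation may stall. The fallback builds the side chain in the other direction under neutral conditions. It sets out from bisphenol 22. A twofold Mitsunobu reaction with ethyl (S)-lactate 23 (PPh3, DIAD, THF) should give, with inversion, the bis-(R)-aryloxypropanoate F4. MeNHOMe·HCl/i-PrMgCl converts F4 into the bis-Weinreb amide F5. Addition of (3,4-dimethoxyphenyl)magnesium bromide 25 at −20 °C gives the bis-ketone, and the route is rejoined at 28.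

Step 18. The twofold reduction may show insufficient facial selectivity if a chelated pathway competes, which would give erythro material at one or both side chains. The fallback uses the opposite, reliably chelation-controlled sense and then inverts the carbinols. It sets out from bis-ketone 28. Zn(BH4)2 in Et2O at 0 °C should give the bis-erythro alcohol F6 (1S,2R in each side chain). A twofold Mitsunobu inversion with 4-nitrobenzoic acid (PPh3, DIAD) gives the bis(4-nitrobenzoate) F7 with (1R,2R) side chains. K2CO3 in MeOH removes the esters, and the route is rejoined at 29.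

Further compounds
F1 | step 12 | (2R,3R,4R)-1-[3-(allyloxy)-4-(tosyloxy)phenyl]-4-hydroxy-4-[3-methoxy-4-(tosyloxy)phenyl]-2,3-dimethylbutan-1-one | O[C@@H](c1ccc(OS(=O)(=O)c2ccc(C)cc2)c(OC)c1)[C@H](C)[C@H](C(=O)c1ccc(OS(=O)(=O)c2ccc(C)cc2)c(OCC=C)c1)C
F2 | step 12 | (1R,2R,3R)-4-[3-(allyloxy)-4-(tosyloxy)phenyl]-1-[3-methoxy-4-(tosyloxy)phenyl]-2,3-dimethyl-4-oxobutyl methanesulfonate | CS(=O)(=O)O[C@@H](c1ccc(OS(=O)(=O)c2ccc(C)cc2)c(OC)c1)[C@H](C)[C@H](C(=O)c1ccc(OS(=O)(=O)c2ccc(C)cc2)c(OCC=C)c1)C
F3 | step 12 | (1R,2R,3R,4S)-4-[3-(allyloxy)-4-(tosyloxy)phenyl]-4-hydroxy-1-[3-methoxy-4-(tosyloxy)phenyl]-2,3-dimethylbutyl methanesulfonate | CS(=O)(=O)O[C@@H](c1ccc(OS(=O)(=O)c2ccc(C)cc2)c(OC)c1)[C@H](C)[C@H]([C@H](O)c1ccc(OS(=O)(=O)c2ccc(C)cc2)c(OCC=C)c1)C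
F4 | step 17 | ethyl (2R)-2-{2-(allyloxy)-4-[(2S,3R,4R,5S)-5-(4-{[(2R)-1-ethoxy-1-oxopropan-2-yl]oxy}-3-methoxyphenyl)-3,4-dimethyloxolan-2-yl]phenoxy}propanoate | CCOC(=O)[C@@H](C)Oc1ccc([C@H]2O[C@H](c3ccc(O[C@H](C)C(=O)OCC)c(OC)c3)[C@H](C)[C@H]2C)cc1OCC=C
F5 | step 17 | (2R)-2-{2-(allyloxy)-4-[(2S,3R,4R,5S)-5-(4-{[(2R)-1-[methoxy(methyl)amino]-1-oxopropan-2-yl]oxy}-3-methoxyphenyl)-3,4-dimethyloxolan-2-yl]phenoxy}-N-methoxy-N-methylpropanamide | CON(C)C(=O)[C@@H](C)Oc1ccc([C@H]2O[C@H](c3ccc(O[C@H](C)C(=O)N(C)OC)c(OC)c3)[C@H](C)[C@H]2C)cc1OCC=C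
F6 | step 18 | bis-erythro isomer of 29 with (1S,2R) configuration in both side chains | COc1ccc([C@H](O)[C@@H](C)Oc2ccc([C@H]3O[C@H](c4ccc(O[C@H](C)[C@@H](O)c5ccc(OC)c(OC)c5)c(OC)c4)[C@H](C)[C@H]3C)cc2OCC=C)cc1OC
F7 | step 18 | bis(4-nitrobenzoate) of 29 with (1R,2R) configuration in both side chains | COc1ccc([C@@H](OC(=O)c2ccc(cc2)[N+](=O)[O-])[C@@H](C)Oc2ccc([C@H]3O[C@H](c4ccc(O[C@H](C)[C@H](OC(=O)c5ccc(cc5)[N+](=O)[O-])c5ccc(OC)c(OC)c5)c(OC)c4)[C@H](C)[C@H]3C)cc2OCC=C)cc1OC
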